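The earlier runs and the new flask were generated by integration from invented constants, and the scatter is random.

If partner is spent in proportion to what remains, the share of it gone in a given time does not depend on its charge, and we can bracket that share by hand.

| flask | left-handed substrate | right-handed substrate | partner | precatalyst | remark | time |
|---|---|---|---|---|---|---|
| south-west | 0.087 M | 0.087 M | 0.104 M | 2.9 mM | run made earlier |  |
| east | 0.043 M | 0.043 M | 0.104 M | 4.3 mM | run made earlier |  |
| winter | 0.087 M | 0.087 M | 0.104 M | 4.3 mM |  | 3.0 d |
| dusk | 0.087 M | 0.087 M | 0.0800 M | 4.3 mM |  | 3.0 d |

| run | time / h | right-handed substrate / % | left-handed substrate / % |
|---|---|---|---|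
| south-west | 1.00 | 51 | 50 |
| south-west | 3.00 | 49 | 49 |
| south-west | 5.00 | 48 | 51 |
| south-west | 8.00 | 47 | 47 |
| south-west | 12.0 | 50 | 44 |
| south-west | 15.0 | 52 | 42 |
| east | 1.00 | 50 | 50 |
| east | 3.00 | 49 | 50 |
| east | 5.00 | 54 | 50 |
| east | 8.00 | 51 | 48 |
| east | 12.0 | 50 | 42 |
| east | 15.0 | 48 | 38 |

(each reading ± 1.5 percentage points)

- free catalyst is single-handed; left-handed substrate and right-handed substrate are mirror images of each other, charged as a racemate, each of them at the stated concentration
- steps thought possible: precatalyst <-> free catalyst; left-handed substrate <-> right-handed substrate; free catalyst + left-handed substrate <-> catalyst intermediate A; partner + catalyst intermediate B -> free catalyst + right-handed product; partner -> decomposition product; free catalyst + right-handed substrate <-> catalyst intermediate B; partner + catalyst intermediate A -> free catalyst + left-handed product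
- an excess is below zero if the other one leads

- which one finishes higher in excess of right-handed substrate over left-handed substrate among what is left of the two ("neither" within 2 percentage points) (winter / dusk / neither)
- excess of right-handed substrate over left-handed substrate among what is left of the two at the end, winter
- excess of right-handed substrate over left-handed substrate among what is left of the two at the end, dusk

Between 8.00 h and 15.0 h of the east run, c(left-handed substrate) falls at 1.23 mM/h. The south-west run, with twice the substrate and less precatalyst, reads 1.24 mM/h over the same hours; but substrate and precatalyst changed together, partner not at all, and each rate carries the scatter, so these two rates do not show what the rate follows. Right-handed substrate stays flat within the scatter.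

Our quantity, an assumption that these runs do not test, is the pseudo-first-order constant of partner, the east rate over c(partner): 0.0118 /h. Held flat for 3.0 d, it spends 57.3% of the partner, our lower bound, since the east readings stand still up to 5.00 h and the rate was still climbing. For the upper bound we let the constant grow in proportion to time and reach this value at the middle of the window, which spends 93.0%.

Each partner makes one product, so conversion is this share times c(partner) over both substrates charged. Right-handed substrate has been seen flat up to 15.0 h and no further; if we assume it stays untouched for the whole time, the excess is conversion over what remains, so our edges of the excess are estimates resting on that assumption. Winter's lower edge is conversion 34.2%, excess 52.0%. Dusk runs from 26.3% to 42.8%, excess 35.7% to 74.8%. Winter's upper conversion, 55.6%, overshoots the left-handed half of the charge, so going round again we cap it there, and winter's upper edge is complete excess. Winter has more partner than dusk at the same share, so we commit to winter.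

The forecast says winter, with 50% and 37%, on the ground that “Over 3 days, partner limits conversion”. Its winter value lies just under our lower edge, and its dusk value inside our bracket.

    precatalyst ⇌ free catalyst (K = 1.50, k = 0.0180 /h)
    left-handed substrate ⇌ right-handed substrate (k = 0.00400 /h)
    free catalyst + left-handed substrate ⇌ catalyst intermediate A (K = 41.0 /M, k = 370 /M/h)
    partner + catalyst intermediate B → free catalyst + right-handed product (k = 1.10 /M/h)
    partner → decomposition product (k = 1.40 × 10⁻⁴ /h)
    free catalyst + right-handed substrate ⇌ catalyst intermediate B (K = 12.0 /M, k = 140 /M/h)
    partner + catalyst intermediate A → free catalyst + left-handed product (k = 32.0 /M/h)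

The flask gives winter, with 62.9% for winter and 45.7% for dusk, both inside our brackets. But the assumption under those brackets does not hold in winter: right-handed substrate is down to 85% of its charge, and the 47.8% that has reacted there gives 91.6% by our formula, higher than the flask's excess. We carry the constant to a neighbour, winter with 0.042 M of partner: the same shares give conversion from 13.8% to 22.5%, and that flask ends with left-handed product at 21.3%.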